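**Plan**

- Retrosynthesis: the (E)-propenyl group on C5 is traced back through CHO to a nitrile. The dihydrofuran ring is then opened at the aryl ether bond O1–C7a, the C2 carbinol goes back to a ketone, and the C3–C3a bond is cut as a ketone α-arylation. This leaves 3-bromo-4,5-dimethoxybenzaldehyde and 1-(3,4,5-trimethoxyphenyl)propan-1-one.
- Forward order: the chain is joined first (C3–C3a), both stereocentres are set on the open chain, the furan ring closes as the last ring, and the C5 side chain is finished at the end.
- Enabling feature: on ring A, C7a bears an oxygen squeezed between C7–OMe and C3a, and C5 (the carbon that ends as propenyl) is para to it. With C5 held at the nitrile level, the C7a–OMe of the veratrole unit becomes an SNAr nucleofuge, so the C2 alkoxide takes the place of methoxide (aromatic transetherification). No halogen or metal is needed at C7a, and the bromoveratraldehyde supplies every ring A substituent.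
- Stereochemistry: one dynamic kinetic asymmetric hydrogenation of the racemic α-aryl ketone should give the (1R,2R)-anti alcohol (catalyst sets the carbinol, Felkin–Anh preference selects the C3 epimer). The ring closure breaks no bond at C2 or C3, so anti becomes trans-(2R,3R). The nitrile helper is then converted into the propenyl group.

Key step: step 4

**Route**

Step 1
Reactants: 1 3-bromo-4,5-dimethoxybenzaldehyde
Product: 3 3-bromo-4,5-dimethoxybenzonitrile, via aldoxime 2 (not isolated)
Conditions: NH2OH·HCl (1.3 equiv), DMSO, 100 °C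
Reagents that add atoms: hydroxylamine hydrochloride, NO.Cl
Why: Condensation to the aldoxime and acid-promoted dehydration in hot DMSO (one-pot aldehyde-to-nitrile conversion); the aryl bromide and methyl ethers are inert.

Step 2
Reactants: 3 3-bromo-4,5-dimethoxybenzonitrile; 4 1-(3,4,5-trimethoxyphenyl)propan-1-one
Product: 5 racemic 4,5-dimethoxy-3-[1-oxo-1-(3,4,5-trimethoxyphenyl)propan-2-yl]benzonitrile
Conditions: Pd2(dba)3 (1.5 mol %), Xantphos (3.6 mol %), NaOt-Bu (1.3 equiv), toluene, 80 °C
Reagents that add atoms: none
Why: Pd-catalysed ketone α-arylation (Buchwald–Hartwig type): zerovalent palladium inserts into the C–Br bond of 3, the sodium enolate of 4 displaces bromide on palladium and C–C reductive elimination forms the C3–C3a bond; the hindered tertiary α-carbon of the product resists a second arylation, the nitrile is inert, and the new stereocentre is formed racemic on purpose because step 3 resolves it dynamically.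

Step 3
Reactants: 5 racemic 4,5-dimethoxy-3-[1-oxo-1-(3,4,5-trimethoxyphenyl)propan-2-yl]benzonitrile
Product: 6 3-[(1R,2R)-1-hydroxy-1-(3,4,5-trimethoxyphenyl)propan-2-yl]-4,5-dimethoxybenzonitrile
Conditions: RuCl2[(S)-XylBINAP][(S)-DAIPEN] (0.5 mol %), KOt-Bu (20 mol %), H2 (8 atm), i-PrOH, 25 °C
Reagents that add atoms: none
Why: Noyori bifunctional hydrogenation with dynamic kinetic resolution: KOt-Bu epimerises the α-aryl stereocentre through the enolate faster than hydride transfer, the (S),(S)-catalyst (which gives (R)-1-arylalkanols from aryl alkyl ketones) should set the carbinol as R, and the Felkin–Anh preference (hydride anti to the ring A aryl group) makes the (R)-ketone the fast-reacting epimer, so the (1R,2R)-anti alcohol is expected; nitrile and aryl ethers are not reduced.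

Step 4
Reactants: 6 3-[(1R,2R)-1-hydroxy-1-(3,4,5-trimethoxyphenyl)propan-2-yl]-4,5-dimethoxybenzonitrile
Product: 7 (2R,3R)-7-methoxy-3-methyl-2-(3,4,5-trimethoxyphenyl)-2,3-dihydro-1-benzofuran-5-carbonitrile
Conditions: NaH (1.2 equiv), THF–DMPU (4:1), 0 to 65 °C
Reagents that add atoms: none
Why: Deprotonation gives the C2 alkoxide, which adds to C7a ipso to its methoxy group to form a Meisenheimer complex whose negative charge is carried by C5 and its nitrile; loss of methoxide re-aromatises ring A (addition–elimination SNAr, an aromatic transetherification). The closest known reaction type is the base-induced ring closure with methoxide as nucleofuge ortho or para to an acceptor (as in xanthone formation from 2-hydroxy-2'-methoxybenzophenones), together with SNAr closures of dihydrobenzofurans from activated aryl fluorides. The furan ring closes in the 5-exo-trig mode onto C7a (counting the C7a=C7 bond of ring A). No stereocentre is made: the C2–O and C3–C bonds are not broken, so the anti (1R,2R) arrangement of 6 is carried over unchanged as trans-(2R,3R). The step needs site selectivity for C7a–OMe over C7–OMe, the nitrile carbon and the three methoxy groups of the other ring; this is secured because only C7a is para to the nitrile and within reach of a five-membered transition state, and because its methoxy group is twisted out of conjugation by its two ortho neighbours (C7–OMe and C3a). The high effective molarity of the tethered alkoxide and the release of methanol should make the exchange effectively irreversible.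

Step 5
Reactants: 7 (2R,3R)-7-methoxy-3-methyl-2-(3,4,5-trimethoxyphenyl)-2,3-dihydro-1-benzofuran-5-carbonitrile
Product: 9 (2R,3R)-7-methoxy-3-methyl-2-(3,4,5-trimethoxyphenyl)-2,3-dihydro-1-benzofuran-5-carbaldehyde, via N-aluminio aldimine 8 (not isolated)
Conditions: i-Bu2AlH (1.3 equiv), CH2Cl2, −78 °C; then aq. KNaC4H4O6, rt
Reagents that add atoms: water, O
Why: Partial reduction of a nitrile: one hydride adds at −78 °C, the N-aluminio aldimine resists further reduction and is hydrolysed to the aldehyde on work-up; aryl ethers and both stereocentres are untouched.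

Step 6
Reactants: 9 (2R,3R)-7-methoxy-3-methyl-2-(3,4,5-trimethoxyphenyl)-2,3-dihydro-1-benzofuran-5-carbaldehyde
Product: 10 (2R,3R)-7-methoxy-3-methyl-5-[(1E)-prop-1-en-1-yl]-2-(3,4,5-trimethoxyphenyl)-2,3-dihydro-1-benzofuran
Conditions: 5-(ethylsulfonyl)-1-phenyl-1H-tetrazole, KN(SiMe3)2, DME, −60 °C; then 9, −60 °C to rt
Reagents that add atoms: 5-(ethylsulfonyl)-1-phenyl-1H-tetrazole, CCS(=O)(=O)c1nnnn1-c1ccccc1
Why: Julia–Kocienski olefination: the metalated ethyl sulfone adds to the aldehyde, the tetrazole migrates to oxygen (Smiles rearrangement) and anti elimination of SO2 and tetrazololate should give the (E)-propenyl group, which is favoured kinetically with potassium in DME and thermodynamically for an aryl-conjugated alkene; the conditions do not touch C2 or C3.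

**Compound list**

1 | 3-bromo-4,5-dimethoxybenzaldehyde | COc1cc(C=O)cc(Br)c1OC | starting material
2 | (E)-3-bromo-4,5-dimethoxybenzaldehyde oxime | COc1cc(/C=N/O)cc(Br)c1OC | intermediate (not isolated)
3 | 3-bromo-4,5-dimethoxybenzonitrile | COc1cc(C#N)cc(Br)c1OC | intermediate
4 | 1-(3,4,5-trimethoxyphenyl)propan-1-one | CCC(=O)c1cc(OC)c(OC)c(OC)c1 | starting material
5 | racemic 4,5-dimethoxy-3-[1-oxo-1-(3,4,5-trimethoxyphenyl)propan-2-yl]benzonitrile | COc1cc(C#N)cc(C(C)C(=O)c2cc(OC)c(OC)c(OC)c2)c1OC | intermediate
6 | 3-[(1R,2R)-1-hydroxy-1-(3,4,5-trimethoxyphenyl)propan-2-yl]-4,5-dimethoxybenzonitrile | COc1cc(C#N)cc([C@@H](C)[C@H](c2cc(OC)c(OC)c(OC)c2)O)c1OC | intermediate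
7 | (2R,3R)-7-methoxy-3-methyl-2-(3,4,5-trimethoxyphenyl)-2,3-dihydro-1-benzofuran-5-carbonitrile | N#Cc1cc(OC)c2c(c1)[C@@H](C)[C@H](c1cc(OC)c(OC)c(OC)c1)O2 | intermediate
8 | N-[bis(2-methylpropyl)alumanyl]-1-[(2R,3R)-7-methoxy-3-methyl-2-(3,4,5-trimethoxyphenyl)-2,3-dihydro-1-benzofuran-5-yl]methanimine | CC(C)C[Al](CC(C)C)N=Cc1cc(OC)c2c(c1)[C@@H](C)[C@H](c1cc(OC)c(OC)c(OC)c1)O2 | intermediate (not isolated)
9 | (2R,3R)-7-methoxy-3-methyl-2-(3,4,5-trimethoxyphenyl)-2,3-dihydro-1-benzofuran-5-carbaldehyde | O=Cc1cc(OC)c2c(c1)[C@@H](C)[C@H](c1cc(OC)c(OC)c(OC)c1)O2 | intermediate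
10 | (2R,3R)-7-methoxy-3-methyl-5-[(1E)-prop-1-en-1-yl]-2-(3,4,5-trimethoxyphenyl)-2,3-dihydro-1-benzofuran | C/C=C/c1cc(OC)c2c(c1)[C@@H](C)[C@H](c1cc(OC)c(OC)c(OC)c1)O2 | target

**Step count and risks**

Total steps: 6. Longest linear sequence: 6 steps (1 → 3 → 5 → 6 → 7 → 9 → 10).

Steps most likely to fail:

1. Step 3 (dynamic kinetic hydrogenation). Enolisation of the ketone may be slower than hydride delivery, so that the slow-reacting epimer is also reduced and diastereocontrol falls; coordination of the nitrile may also slow the catalyst and erode enantiocontrol. The fallback sets out from 5 and returns at 6. Reduction of 5 with LiBH(s-Bu)3 in THF at −78 °C under Felkin–Anh control should give the racemic anti alcohol F1. Esterification with (S)-2-methoxy-2-phenylacetic acid (DCC, DMAP, CH2Cl2) gives two diastereomeric esters, the (1R,2R)-alcohol ester F2 and the (1S,2S)-alcohol ester F3, to be separated by chromatography or crystallisation. LiOH in THF–MeOH–H2O at rt cleaves F2 to 6.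

2. Step 4 (ring closure). Expulsion of methoxide from the Meisenheimer complex may be too slow, so that intermolecular attack of the alkoxide on the nitrile or O-demethylation competes. The fallback sets out from 6 and returns at 7. NaSEt in DMF at 100 °C removes the methyl group of the C7a–OMe by SN2 attack at carbon (the only methoxy group whose phenoxide is para to the nitrile) to give the phenol F4. PhNTf2 and K2CO3 in THF triflate the phenol selectively to give the aryl triflate F5. Pd(OAc)2, 2-(di-tert-butylphosphino)-1,1'-binaphthyl and K3PO4 in toluene at 80 °C then close the same O1–C7a bond by oxidative addition, alkoxide exchange and C–O reductive elimination (Buchwald–Hartwig etherification), giving 7.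

3. Step 6 (olefination). Kinetic control of the alkene geometry may be incomplete, leaving a mixture of double-bond isomers. The fallback sets out from 9 and returns at 10. EtMgBr in THF at 0 °C adds to 9 to give the carbinol F6 (both epimers at the new centre serve). Catalytic p-toluenesulfonic acid in toluene at 60 °C dehydrates F6 through the para-alkoxybenzylic cation to the thermodynamically preferred (E)-alkene 10.

**Further compounds**

F1 | step 3 | racemic anti alcohol, (1R,2R)- and (1S,2S)-3-[1-hydroxy-1-(3,4,5-trimethoxyphenyl)propan-2-yl]-4,5-dimethoxybenzonitrile | COc1cc(C#N)cc([C@@H](C)[C@H](c2cc(OC)c(OC)c(OC)c2)O)c1OC.COc1cc(C#N)cc([C@H](C)[C@@H](c2cc(OC)c(OC)c(OC)c2)O)c1OC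
F2 | step 3 | (1R,2R)-2-(5-cyano-2,3-dimethoxyphenyl)-1-(3,4,5-trimethoxyphenyl)propyl (2S)-2-methoxy-2-phenylacetate | COc1cc(C#N)cc([C@@H](C)[C@H](c2cc(OC)c(OC)c(OC)c2)OC(=O)[C@@H](OC)c2ccccc2)c1OC
F3 | step 3 | (1S,2S)-2-(5-cyano-2,3-dimethoxyphenyl)-1-(3,4,5-trimethoxyphenyl)propyl (2S)-2-methoxy-2-phenylacetate | COc1cc(C#N)cc([C@H](C)[C@@H](c2cc(OC)c(OC)c(OC)c2)OC(=O)[C@@H](OC)c2ccccc2)c1OC
F4 | step 4 | 4-hydroxy-3-[(1R,2R)-1-hydroxy-1-(3,4,5-trimethoxyphenyl)propan-2-yl]-5-methoxybenzonitrile | COc1cc(C#N)cc([C@@H](C)[C@H](c2cc(OC)c(OC)c(OC)c2)O)c1O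
F5 | step 4 | 4-cyano-2-[(1R,2R)-1-hydroxy-1-(3,4,5-trimethoxyphenyl)propan-2-yl]-6-methoxyphenyl trifluoromethanesulfonate | COc1cc(C#N)cc([C@@H](C)[C@H](c2cc(OC)c(OC)c(OC)c2)O)c1OS(=O)(=O)C(F)(F)F
F6 | step 6 | 1-[(2R,3R)-7-methoxy-3-methyl-2-(3,4,5-trimethoxyphenyl)-2,3-dihydro-1-benzofuran-5-yl]propan-1-ol (both carbinol epimers) | CCC(O)c1cc(OC)c2c(c1)[C@@H](C)[C@H](c1cc(OC)c(OC)c(OC)c1)O2
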